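**Retrosynthetic overview** (flavanone unit: O1, C2, C3, C4, C4a to C8a; flavone unit: the same locants with a double prime)

1. Target 15 comes from its hexabenzyl ether 14 by hydrogenolysis. 14 is the prototropic isomer of the C2-symmetric, 3,3''-ylidene-linked bis(chroman-4-one) 13, so both halves are built as identical units.
2. Key disconnection: both acyl–aryl bonds, C4–C4a of the flavanone unit and C4''–C4a'' of the flavone unit, by twofold Friedel–Crafts acylation of maleic anhydride 10. A 1,3-hydrogen shift then turns one half into the flavone and sets C3; the C2 centre of that half is erased.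
3. Enabling feature: both rings A are phloroglucinol rings, so each 3,5-dioxygenated aryl ether has two identical, doubly activated ortho carbons (C4a, C4a''). C4 and C4'' sit on the neighbouring carbons C3 and C3'', so the chain C4–C3–C3''–C4'' is a hidden 2,3-disubstituted maleic acid with two identical benzylic C–O centres (C2, C2'').
4. 10 comes from alkyne 8 and two molecules of CO2; 8 from (S,S)-ynediol 6 and two molecules of phenol 7 (double Mitsunobu inversion); 6 from ynedione 5, which comes from one acetylene and two molecules of aldehyde 2.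
5. Ring order: the benzene rings are bought; a temporary furan-2,5-dione ring is made in step 5; both pyranone rings C are closed together in step 6.

Key step: step 6

Assumption: in the oxazaborolidine reduction (step 3) the aryl group is taken to act as the larger and the alkynyl group as the smaller carbonyl substituent; if the sense proved opposite, the antipodal catalyst would be used and nothing else changes.

**Step 1**
Reactants: 1 acetylene; 2 4-(benzyloxy)benzaldehyde
Product: 4 1,4-bis[4-(benzyloxy)phenyl]but-2-yne-1,4-diol (rac/meso mixture), via ethynediylbis(magnesium bromide) 3 (not isolated)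
Conditions: EtMgBr (2.0 equiv), Et2O, rt; 2 (2.0 equiv), THF, 0 °C to rt; aq. NH4Cl
Reagents that add atoms: 4-(benzyloxy)benzaldehyde (second molecule of 2), O=Cc1ccc(OCc2ccccc2)cc1
Why: Twofold Grignard 1,2-addition, in which each carbon of the acetylene bis-magnesium reagent adds to one molecule of aldehyde 2 (two molecules of 2 per acetylene), is the classical route to 1,4-diaryl-2-butyne-1,4-diols; the two carbinol centres form without control and are erased in step 2.

**Step 2**
Reactants: 4 1,4-bis[4-(benzyloxy)phenyl]but-2-yne-1,4-diol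
Product: 5 1,4-bis[4-(benzyloxy)phenyl]but-2-yne-1,4-dione
Conditions: MnO2 (activated, excess), CH2Cl2, rt
Reagents that add atoms: none
Why: MnO2 oxidation of benzylic/propargylic alcohols should give the conjugated diaroylacetylene without touching the benzyl ethers.

**Step 3**
Reactants: 5 1,4-bis[4-(benzyloxy)phenyl]but-2-yne-1,4-dione
Product: 6 (1S,4S)-1,4-bis[4-(benzyloxy)phenyl]but-2-yne-1,4-diol
Conditions: (S)-2-methyl-CBS-oxazaborolidine (20 mol % per C=O), BH3·SMe2 (1.2 equiv per C=O), THF, −30 °C; then MeOH
Reagents that add atoms: none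
Why: Corey–Bakshi–Shibata reduction, in which the catalyst-bound borane delivers hydride to the face defined by the large aryl versus the slim alkynyl substituent, should set the (S) configuration at each carbinol; twofold catalyst control should leave the minor stereoisomer mainly as the separable meso diol.

**Step 4**
Reactants: 6 (1S,4S)-1,4-bis[4-(benzyloxy)phenyl]but-2-yne-1,4-diol; 7 3,5-bis(benzyloxy)phenol
Product: 8 (1R,4R)-1,4-bis[4-(benzyloxy)phenyl]-1,4-bis[3,5-bis(benzyloxy)phenoxy]but-2-yne
Conditions: PPh3 (2.6 equiv), DIAD (2.6 equiv), 7 (2.4 equiv), toluene, 0 °C to rt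
Reagents that add atoms: 3,5-bis(benzyloxy)phenol (second molecule of 7), Oc1cc(OCc2ccccc2)cc(OCc2ccccc2)c1
Why: Twofold Mitsunobu etherification, one molecule of the acidic phenol 7 per carbinol, should proceed by SN2 displacement of the oxyphosphonium with inversion at each carbinol carbon (no β-hydrogen, so no elimination), fixing both future C2-type centres; any leakage at one centre would appear as the separable meso bis-ether.

**Step 5**
Reactants: 8 (1R,4R)-1,4-bis[4-(benzyloxy)phenyl]-1,4-bis[3,5-bis(benzyloxy)phenoxy]but-2-yne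
Product: 10 3,4-bis{(R)-[4-(benzyloxy)phenyl][3,5-bis(benzyloxy)phenoxy]methyl}furan-2,5-dione, via maleic diacid 9 (not isolated)
Conditions: Ni(acac)2(bpy) (10 mol %), Zn powder (3 equiv), MgBr2 (3 equiv), MS 3 Å, CO2 (1 atm), DMF, rt; then dilute aq. HCl, 0 °C
Reagents that add atoms: carbon dioxide (two molecules), O=C=O.O=C=O
Why: Nickel-catalysed reductive double carboxylation of an internal alkyne with CO2 (oxidative cyclisation at zerovalent nickel with the first CO2, then insertion of a second CO2 promoted by MgBr2) should add one carboxyl carbon to each alkyne carbon, syn across the triple bond; the 2,3-disubstituted maleic acid closes to the anhydride on acidification and the two stereocentres are not involved.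

**Step 6**
Reactants: 10 3,4-bis{(R)-[4-(benzyloxy)phenyl][3,5-bis(benzyloxy)phenoxy]methyl}furan-2,5-dione
Product: 14 (2S,3R)-5,7-bis(benzyloxy)-2-[4-(benzyloxy)phenyl]-3-{5,7-bis(benzyloxy)-2-[4-(benzyloxy)phenyl]-4-oxo-4H-chromen-3-yl}chroman-4-one, via keto acid 11 (not isolated), via mixed trifluoroacetic anhydride 12 (not isolated), via bischromanonylidene 13 (not isolated)
Conditions: Sc(OTf)3 (20 mol %), TFAA (3 equiv), CH2Cl2–MeNO2 (4:1), −20 °C to rt; aq. NaHCO3
Reagents that add atoms: none
Why: Sc(OTf)3 activates one anhydride carbonyl (C4) for attack by the ortho carbon (C4a) of the neighbouring 3,5-bis(benzyloxy)phenoxy ring, closing the first pyranone by 6-exo-trig Friedel–Crafts acylation and releasing the C4'' acid 11, which TFAA converts into mixed anhydride 12 for the same 6-exo-trig closure onto the second ring to give the C2-symmetric bis-ylidene 13. The closest known reaction type is the anhydride-mediated cyclisation of 2-(aryloxymethyl)acrylic acids to 3-ylidenechroman-4-ones, run here in both directions. Strained, cross-conjugated 13 should then tautomerise under the acid present: protonation of the carbonyl of one unit and loss of the C2 proton of the other unit (the γ-position of that enone) gives a dienol whose ketonisation puts hydrogen on C3 of the first unit, so the unit that lost its C2 hydrogen becomes the aromatic 4-pyranone (flavone) ring and the first unit the flavanone; the halves are homotopic, so either direction (or tautomerisation of 11 before the second closure) gives the same compound. No stereocentre comes from a reagent: C2 is the surviving centre from step 4 (its descriptor changes from R to S only because C3 becomes sp3), and C3 is set under thermodynamic control by acid-mediated enolisation, which places the C2 aryl and C3 flavonyl groups trans-diequatorial (2S,3R). The step needs ring-A regioselectivity (both ortho positions of each phloroglucinol ring are identical and the para position cannot reach), six- over seven-membered closure (each arene reaches only the carbonyl on its own alkene carbon through a six-membered transition state) and retention at C2 (no base is present, so retro-oxa-Michael opening and β-aryloxide elimination are avoided).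

**Step 7**
Reactants: 14 (2S,3R)-5,7-bis(benzyloxy)-2-[4-(benzyloxy)phenyl]-3-{5,7-bis(benzyloxy)-2-[4-(benzyloxy)phenyl]-4-oxo-4H-chromen-3-yl}chroman-4-one
Product: 15 (2S,3R)-5,7-dihydroxy-3-[5,7-dihydroxy-2-(4-hydroxyphenyl)-4-oxo-4H-chromen-3-yl]-2-(4-hydroxyphenyl)chroman-4-one
Conditions: H2 (1 atm), Pd/C (10 %), EtOAc–MeOH, rt
Reagents that add atoms: none
Why: Catalytic hydrogenolysis should cleave all six benzyl ethers under neutral conditions, which avoids the base-induced ring opening that would racemise C2, while the pyranone rings should not be reduced at 1 atm.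

**Compound list**

1 | acetylene | C#C | starting material
2 | 4-(benzyloxy)benzaldehyde | O=Cc1ccc(OCc2ccccc2)cc1 | starting material
3 | ethynediylbis(magnesium bromide) | Br[Mg]C#C[Mg]Br | intermediate
4 | 1,4-bis[4-(benzyloxy)phenyl]but-2-yne-1,4-diol (rac/meso mixture) | OC(C#CC(O)c1ccc(OCc2ccccc2)cc1)c1ccc(OCc2ccccc2)cc1 | intermediate
5 | 1,4-bis[4-(benzyloxy)phenyl]but-2-yne-1,4-dione | O=C(C#CC(=O)c1ccc(OCc2ccccc2)cc1)c1ccc(OCc2ccccc2)cc1 | intermediate
6 | (1S,4S)-1,4-bis[4-(benzyloxy)phenyl]but-2-yne-1,4-diol | O[C@H](C#C[C@@H](O)c1ccc(OCc2ccccc2)cc1)c1ccc(OCc2ccccc2)cc1 | intermediate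
7 | 3,5-bis(benzyloxy)phenol | Oc1cc(OCc2ccccc2)cc(OCc2ccccc2)c1 | starting material
8 | (1R,4R)-1,4-bis[4-(benzyloxy)phenyl]-1,4-bis[3,5-bis(benzyloxy)phenoxy]but-2-yne | C(#C[C@H](Oc1cc(OCc2ccccc2)cc(OCc2ccccc2)c1)c1ccc(OCc2ccccc2)cc1)[C@H](Oc1cc(OCc2ccccc2)cc(OCc2ccccc2)c1)c1ccc(OCc2ccccc2)cc1 | intermediate
9 | (Z)-2,3-bis{(R)-[4-(benzyloxy)phenyl][3,5-bis(benzyloxy)phenoxy]methyl}but-2-enedioic acid | OC(=O)/C(=C(\C(=O)O)[C@H](Oc1cc(OCc2ccccc2)cc(OCc2ccccc2)c1)c1ccc(OCc2ccccc2)cc1)[C@H](Oc1cc(OCc2ccccc2)cc(OCc2ccccc2)c1)c1ccc(OCc2ccccc2)cc1 | intermediate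
10 | 3,4-bis{(R)-[4-(benzyloxy)phenyl][3,5-bis(benzyloxy)phenoxy]methyl}furan-2,5-dione | O=C1OC(=O)C([C@H](Oc2cc(OCc3ccccc3)cc(OCc3ccccc3)c2)c2ccc(OCc3ccccc3)cc2)=C1[C@H](Oc1cc(OCc2ccccc2)cc(OCc2ccccc2)c1)c1ccc(OCc2ccccc2)cc1 | intermediate
11 | (Z,3R)-3-[4-(benzyloxy)phenyl]-3-[3,5-bis(benzyloxy)phenoxy]-2-{(2R)-5,7-bis(benzyloxy)-2-[4-(benzyloxy)phenyl]-4-oxochroman-3-ylidene}propanoic acid | O=C1c2c(OCc3ccccc3)cc(OCc3ccccc3)cc2O[C@H](c2ccc(OCc3ccccc3)cc2)/C1=C(/C(=O)O)[C@H](Oc1cc(OCc2ccccc2)cc(OCc2ccccc2)c1)c1ccc(OCc2ccccc2)cc1 | intermediate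
12 | mixed anhydride of acid 11 with trifluoroacetic acid | O=C1c2c(OCc3ccccc3)cc(OCc3ccccc3)cc2O[C@H](c2ccc(OCc3ccccc3)cc2)/C1=C(/C(=O)OC(=O)C(F)(F)F)[C@H](Oc1cc(OCc2ccccc2)cc(OCc2ccccc2)c1)c1ccc(OCc2ccccc2)cc1 | intermediate
13 | (Z,2R,2''R)-5,5'',7,7''-tetrakis(benzyloxy)-2,2''-bis[4-(benzyloxy)phenyl]-3,3''-bi(chroman-3-ylidene)-4,4''-dione | O=C1c2c(OCc3ccccc3)cc(OCc3ccccc3)cc2O[C@H](c2ccc(OCc3ccccc3)cc2)/C1=C1\[C@@H](c2ccc(OCc3ccccc3)cc2)Oc2cc(OCc3ccccc3)cc(OCc3ccccc3)c2C1=O | intermediate
14 | (2S,3R)-5,7-bis(benzyloxy)-2-[4-(benzyloxy)phenyl]-3-{5,7-bis(benzyloxy)-2-[4-(benzyloxy)phenyl]-4-oxo-4H-chromen-3-yl}chroman-4-one | O=C1c2c(OCc3ccccc3)cc(OCc3ccccc3)cc2O[C@H](c2ccc(OCc3ccccc3)cc2)[C@H]1c1c(-c2ccc(OCc3ccccc3)cc2)oc2cc(OCc3ccccc3)cc(OCc3ccccc3)c2c1=O | intermediate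
15 | (2S,3R)-5,7-dihydroxy-3-[5,7-dihydroxy-2-(4-hydroxyphenyl)-4-oxo-4H-chromen-3-yl]-2-(4-hydroxyphenyl)chroman-4-one | O=C1c2c(O)cc(O)cc2O[C@H](c2ccc(O)cc2)[C@H]1c1c(-c2ccc(O)cc2)oc2cc(O)cc(O)c2c1=O | target

**Step count and risks**

Total steps: 7. Longest linear sequence: 7 steps.

The three steps most likely to fail:

Step 5. The alkenylnickel intermediates carry an aryloxy group on the neighbouring carbon, so β-aryloxide elimination to an allene, or insertion of zerovalent nickel into the propargylic C–O bond, may outrun the second CO2 insertion; coordination of an alkyne flanked by two branched substituents may also be slow. The fallback sets out from 8 and uses an oxidative bis(methoxycarbonylation) with divalent palladium (Pd(OAc)2 cat., p-benzoquinone, CO 1 atm, MeOH–THF, rt), in which a Pd–CO2Me species adds syn to the alkyne and CO insertion and methanolysis follow without a low-valent metal. This should give dimethyl (Z)-2,3-bis{(R)-[4-(benzyloxy)phenyl][3,5-bis(benzyloxy)phenoxy]methyl}but-2-enedioate F1. Cleavage of both methyl esters with Me3SnOH (1,2-dichloroethane, 80 °C; a mild hydroxide source that should limit vinylogous β-elimination of aryloxide) and acidification would return to the route at diacid 9, which closes to 10.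

Step 6. Lewis-acid-induced heterolysis of the 4-alkoxybenzylic C2–O bonds (loss of configuration or of the phenol) may compete with acylation, intermolecular trifluoroacetylation of the electron-rich rings may intervene, and the second closure may stall because the twofold ylidene 13 is strained. The fallback sets out from 10: Sc(OTf)3 alone, without TFAA, should stop after the first closure at keto acid 11, which would be isolated. Brief treatment with TsOH (cat., CH2Cl2, rt) should move the double bond into the ring and give (3S)-3-[4-(benzyloxy)phenyl]-3-[3,5-bis(benzyloxy)phenoxy]-2-{5,7-bis(benzyloxy)-2-[4-(benzyloxy)phenyl]-4-oxo-4H-chromen-3-yl}propanoic acid F2 (both C2 epimers), so the strain is removed before the second ring is made. That ring is then closed with TFAA alone (CH2Cl2, 0 °C) as a plain cyclisation of a saturated 3-aryl-3-aryloxypropanoic acid to a flavanone, returning to the route at 14.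

Step 4. The oxyphosphonium intermediate sits on a doubly activated (propargylic and 4-alkoxybenzylic) carbon and may ionise in part, which would erode stereochemical fidelity (meso bis-ether) or divert material to an allenyl ether by SN2' attack. The fallback sets out from 5: reduction with the antipodal (R)-oxazaborolidine under the step 3 conditions should give (1R,4R)-1,4-bis[4-(benzyloxy)phenyl]but-2-yne-1,4-diol F3. Both C–O bonds would then be formed at the aryl carbon, with retention at the carbinol carbons, by metal-free O-arylation of the sodium alkoxide (t-BuONa, toluene, rt) with [3,5-bis(benzyloxy)phenyl](2,4,6-trimethoxyphenyl)iodonium 4-methylbenzenesulfonate F4 (prepared from 1,3-bis(benzyloxy)-5-iodobenzene, mCPBA, TsOH and 1,3,5-trimethoxybenzene). This returns to the route at 8.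

**Further compounds**

F1 | step 5 | dimethyl (Z)-2,3-bis{(R)-[4-(benzyloxy)phenyl][3,5-bis(benzyloxy)phenoxy]methyl}but-2-enedioate | COC(=O)/C(=C(\C(=O)OC)[C@H](Oc1cc(OCc2ccccc2)cc(OCc2ccccc2)c1)c1ccc(OCc2ccccc2)cc1)[C@H](Oc1cc(OCc2ccccc2)cc(OCc2ccccc2)c1)c1ccc(OCc2ccccc2)cc1
F2 | step 6 | (3S)-3-[4-(benzyloxy)phenyl]-3-[3,5-bis(benzyloxy)phenoxy]-2-{5,7-bis(benzyloxy)-2-[4-(benzyloxy)phenyl]-4-oxo-4H-chromen-3-yl}propanoic acid (C2 epimers) | OC(=O)C([C@H](Oc1cc(OCc2ccccc2)cc(OCc2ccccc2)c1)c1ccc(OCc2ccccc2)cc1)c1c(-c2ccc(OCc3ccccc3)cc2)oc2cc(OCc3ccccc3)cc(OCc3ccccc3)c2c1=O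
F3 | step 4 | (1R,4R)-1,4-bis[4-(benzyloxy)phenyl]but-2-yne-1,4-diol | O[C@@H](C#C[C@H](O)c1ccc(OCc2ccccc2)cc1)c1ccc(OCc2ccccc2)cc1
F4 | step 4 | [3,5-bis(benzyloxy)phenyl](2,4,6-trimethoxyphenyl)iodonium 4-methylbenzenesulfonate | COc1cc(OC)c([I+]c2cc(OCc3ccccc3)cc(OCc3ccccc3)c2)c(OC)c1.Cc1ccc(cc1)S(=O)(=O)[O-]
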